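All three C-prenyl groups are traced back to O-allyl ethers. C6 and C8 of ring A and C5' of ring B each stand ortho to a phenolic oxygen (O5, O7, O4'), so heating one tri-O-allyl (2S)-flavanone should shift all three allyl groups from oxygen to carbon by aromatic Claisen rearrangement, making three aryl–CH2 bonds at once without closing a ring or touching C2. The precursor, (2S)-5,7-bis(allyloxy)-2-(4-allyloxy-3-methoxyphenyl)chroman-4-one, comes from rhodium-catalysed asymmetric addition of an arylboronic acid to 5,7-bis(allyloxy)chromone, which sets C2. Triple cross-metathesis with 2-methylbut-2-ene then converts allyl into prenyl.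

Key step: step 6

Remarks on the chemistry:
- C2 is bonded directly to the arene, so ring B enters as an arylboronic acid made from 4-bromo-2-methoxyphenol. A benzaldehyde such as vanillin carries the C2 carbon itself and fits only the aldol route kept as a fallback.
- Step 1 consumes two molecules of allyl bromide and step 7 three molecules of 2-methylbut-2-ene. The equivalents beyond the one on the Reactants line are entered as reagents that add atoms.
- The order of the three shifts in step 6 is not fixed. Compounds 12 and 13 show one representative sequence, and every other order should lead to the same product.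
- Assumption: the (S)-bisphosphine in step 5 is expected to give (2S), by analogy with additions to cyclic enones. Should the sense be opposite, the (R)-ligand is used.

Step 1
Reactants: 1 2,4,6-trihydroxyacetophenone; 2 allyl bromide
Product: 3 1-[2,4-bis(allyloxy)-6-hydroxyphenyl]ethan-1-one
Conditions: allyl bromide (2.1 equiv in all), K2CO3 (2.2 equiv), acetone, reflux
Reagents that add atoms: allyl bromide (second equivalent), C=CCBr
Why: Williamson ether synthesis in which two equivalents of allyl bromide alkylate the 2- and 4-hydroxyls and which should stop at the bis-ether because the last ortho hydroxyl is held in a hydrogen bond to the acetyl carbonyl and is the least nucleophilic.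

Step 2
Reactants: 3 1-[2,4-bis(allyloxy)-6-hydroxyphenyl]ethan-1-one
Product: 5 5,7-bis(allyloxy)-4H-chromen-4-one, via enaminone 4 (not isolated)
Conditions: DMF-DMA, toluene, 95 °C; then conc. HCl, CH2Cl2, rt
Reagents that add atoms: N,N-dimethylformamide dimethyl acetal, COC(OC)N(C)C
Why: Enaminone route to chromones, in which the methyl ketone condenses with the amide acetal and acid then promotes addition of the phenol to the β-carbon and loss of dimethylamine, closing the pyranone while the allyl ethers stay intact.

Step 3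
Reactants: 6 4-bromo-2-methoxyphenol; 2 allyl bromide
Product: 7 1-(allyloxy)-4-bromo-2-methoxybenzene
Conditions: allyl bromide (1.2 equiv), K2CO3, acetone, reflux
Reagents that add atoms: none
Why: Williamson ether synthesis on the single phenol.

Step 4
Reactants: 7 1-(allyloxy)-4-bromo-2-methoxybenzene
Product: 10 [4-(allyloxy)-3-methoxyphenyl]boronic acid, via aryllithium 8 (not isolated), via lithium aryltriisopropoxyborate 9 (not isolated)
Conditions: n-BuLi, THF, −78 °C; B(OiPr)3, −78 °C to rt; 1 M HCl
Reagents that add atoms: triisopropyl borate, CC(C)OB(OC(C)C)OC(C)C; water, O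
Why: Bromine–lithium exchange at −78 °C is faster than ortho-lithiation or deprotonation of the allyl ether, and borate trapping with acidic hydrolysis gives the boronic acid without zerovalent palladium, which could ionise the allyl aryl ether.

Step 5
Reactants: 5 5,7-bis(allyloxy)-4H-chromen-4-one; 10 [4-(allyloxy)-3-methoxyphenyl]boronic acid
Product: 11 (2S)-5,7-bis(allyloxy)-2-[4-(allyloxy)-3-methoxyphenyl]chroman-4-one
Conditions: [Rh(OH)(cod)]2 (cat.), (S)-MeO-F12-BIPHEP [(S)-(6,6'-dimethoxybiphenyl-2,2'-diyl)bis[bis(3,4,5-trifluorophenyl)phosphine]] (cat.), 10 (2–3 equiv), toluene/H2O, 25–40 °C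
Reagents that add atoms: none
Why: Rhodium-catalysed asymmetric 1,4-addition of an arylboronic acid to a chromone (Hayashi–Miyaura reaction), in which the aryl group passes from boron to monovalent rhodium, adds across C2=C3 on the enantioface selected by the (S)-bisphosphine to set (2S), and water protonates the rhodium enolate, while base-free conditions at low temperature disfavour opening of that enolate to the chalcone and the unactivated allyl ether alkenes should not insert.

Step 6
Reactants: 11 (2S)-5,7-bis(allyloxy)-2-[4-(allyloxy)-3-methoxyphenyl]chroman-4-one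
Product: 14 (2S)-6,8-diallyl-2-(3-allyl-4-hydroxy-5-methoxyphenyl)-5,7-dihydroxychroman-4-one, via mono-C-allyl phenol 12 (not isolated), via ring-A diallyl resorcinol 13 (not isolated)
Conditions: 1,2-dichlorobenzene (degassed, dilute), 190 °C, sealed tube, Ar
Reagents that add atoms: none
Why: Each O-allyl group should migrate by a concerted suprafacial [3,3] shift through a chair-like transition state to an ortho carbon, giving a cyclohexadienone that tautomerises to the phenol (aromatic Claisen rearrangement). The O7 allyl can reach C8 or C6, and the O5 allyl reaches C6 directly or, when C6 is already taken, passes through the blocked C6 dienone and a Cope shift to C8; every order therefore drains into the same 6,8-diallyl-5,7-dihydroxy ring A, and because plain allyl has equivalent termini one or two consecutive shifts give the same CH2CH=CH2 chain. In ring B the methoxy group occupies C3', so the O4' allyl can settle only on C5'. The closest known reactions are thermal and Eu(fod)3-promoted Claisen and Claisen–Cope rearrangements of O-allyl and O-prenyl flavonoid ethers. No ring is closed and no stereocentre is created; the selectivity needed is regiochemical, secured by the substitution pattern, together with retention of C2, for which a degassed, neutral, aprotic medium without amine base is chosen so that retro-oxa-Michael opening to the chalcone is not triggered.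

Step 7
Reactants: 14 (2S)-6,8-diallyl-2-(3-allyl-4-hydroxy-5-methoxyphenyl)-5,7-dihydroxychroman-4-one; 15 2-methylbut-2-ene
Product: 16 (2S)-5,7-dihydroxy-2-[4-hydroxy-3-methoxy-5-(3-methylbut-2-en-1-yl)phenyl]-6,8-bis(3-methylbut-2-en-1-yl)chroman-4-one
Conditions: second-generation Grubbs catalyst (H2IMes)(PCy3)Cl2Ru=CHPh (10 mol%), 2-methylbut-2-ene (large excess, three equivalents consumed), CH2Cl2, 40 °C, sealed tube
Reagents that add atoms: 2-methylbut-2-ene (second equivalent), CC=C(C)C; 2-methylbut-2-ene (third equivalent), CC=C(C)C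
Why: Olefin cross-metathesis in which each of the three monosubstituted allyl alkenes takes the isopropylidene unit of one molecule of 2-methylbut-2-ene and gives up its methylene terminus as propene, the large excess of the trisubstituted partner suppressing homodimerisation, while free phenols and the ketone are tolerated and the neutral conditions leave C2 untouched.

Compound list
1 | 2,4,6-trihydroxyacetophenone | CC(=O)c1c(O)cc(O)cc1O | starting material
2 | allyl bromide | C=CCBr | starting material
3 | 1-[2,4-bis(allyloxy)-6-hydroxyphenyl]ethan-1-one | CC(=O)c1c(O)cc(OCC=C)cc1OCC=C | intermediate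
4 | (E)-1-[2,4-bis(allyloxy)-6-hydroxyphenyl]-3-(dimethylamino)prop-2-en-1-one | CN(C)/C=C/C(=O)c1c(O)cc(OCC=C)cc1OCC=C | intermediate
5 | 5,7-bis(allyloxy)-4H-chromen-4-one | O=c1ccoc2cc(OCC=C)cc(OCC=C)c12 | intermediate
6 | 4-bromo-2-methoxyphenol | COc1cc(Br)ccc1O | starting material
7 | 1-(allyloxy)-4-bromo-2-methoxybenzene | C=CCOc1ccc(Br)cc1OC | intermediate
8 | [4-(allyloxy)-3-methoxyphenyl]lithium | [Li]c1ccc(OCC=C)c(OC)c1 | intermediate
9 | lithium [4-(allyloxy)-3-methoxyphenyl]tri(propan-2-yloxy)borate | [Li+].CC(C)O[B-](OC(C)C)(OC(C)C)c1ccc(OCC=C)c(OC)c1 | intermediate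
10 | [4-(allyloxy)-3-methoxyphenyl]boronic acid | OB(O)c1ccc(OCC=C)c(OC)c1 | intermediate
11 | (2S)-5,7-bis(allyloxy)-2-[4-(allyloxy)-3-methoxyphenyl]chroman-4-one | C=CCOc1ccc([C@@H]2CC(=O)c3c(OCC=C)cc(OCC=C)cc3O2)cc1OC | intermediate
12 | (2S)-8-allyl-5-(allyloxy)-2-[4-(allyloxy)-3-methoxyphenyl]-7-hydroxychroman-4-one | C=CCOc1ccc([C@@H]2CC(=O)c3c(OCC=C)cc(O)c(CC=C)c3O2)cc1OC | intermediate
13 | (2S)-6,8-diallyl-2-[4-(allyloxy)-3-methoxyphenyl]-5,7-dihydroxychroman-4-one | C=CCOc1ccc([C@@H]2CC(=O)c3c(O)c(CC=C)c(O)c(CC=C)c3O2)cc1OC | intermediate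
14 | (2S)-6,8-diallyl-2-(3-allyl-4-hydroxy-5-methoxyphenyl)-5,7-dihydroxychroman-4-one | COc1cc([C@@H]2CC(=O)c3c(O)c(CC=C)c(O)c(CC=C)c3O2)cc(CC=C)c1O | intermediate
15 | 2-methylbut-2-ene | CC=C(C)C | starting material
16 | (2S)-5,7-dihydroxy-2-[4-hydroxy-3-methoxy-5-(3-methylbut-2-en-1-yl)phenyl]-6,8-bis(3-methylbut-2-en-1-yl)chroman-4-one | COc1cc([C@@H]2CC(=O)c3c(O)c(CC=C(C)C)c(O)c(CC=C(C)C)c3O2)cc(CC=C(C)C)c1O | target

Total step count: 7
Longest linear sequence: 5 steps (1 → 2 → 5 → 6 → 7, or 3 → 4 → 5 → 6 → 7)

Steps most likely to fail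

1. Step 6. At 190 °C the pyranone may open and reclose by retro-oxa-Michael and oxa-Michael reaction once phenols appear, eroding the configuration at C2, and migration may stall with partly rearranged ethers left. Fallback: the rearrangements are moved to the achiral fragments, setting out from 5 and 7 and returning at 14. Heating 5 in 1,2-dichlorobenzene should give 6,8-diallyl-5,7-dihydroxy-4H-chromen-4-one F1, which has no stereocentre to lose, and NaH/MOMCl in DMF converts it into 6,8-diallyl-5,7-bis(methoxymethoxy)-4H-chromen-4-one F2. Ether 7 is rearranged in the same way to 2-allyl-4-bromo-6-methoxyphenol F3 and protected (NaH, MOMCl) as 1-allyl-5-bromo-3-methoxy-2-(methoxymethoxy)benzene F4. Treatment with n-BuLi at −78 °C gives [3-allyl-5-methoxy-4-(methoxymethoxy)phenyl]lithium F5, B(OiPr)3 gives lithium [3-allyl-5-methoxy-4-(methoxymethoxy)phenyl]tri(propan-2-yloxy)borate F6, and mild aqueous acid gives [3-allyl-5-methoxy-4-(methoxymethoxy)phenyl]boronic acid F7. The rhodium-catalysed asymmetric addition of step 5, now between F2 and F7, should give (2S)-6,8-diallyl-2-[3-allyl-5-methoxy-4-(methoxymethoxy)phenyl]-5,7-bis(methoxymethoxy)chroman-4-one F8, and HCl in MeOH at rt releases 14.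

2. Step 5. Insertion into the electron-rich 5,7-dialkoxychromone may be slow, so that protodeboronation of 10 competes, and opening of the rhodium enolate to a chalcone may lower the enantiomeric purity. Fallback: an aldol route with resolution, setting out from 3 and returning at 11. Vanillin is O-allylated with 2 (K2CO3, acetone) to 4-(allyloxy)-3-methoxybenzaldehyde F9. Claisen–Schmidt condensation with 3 (KOH, EtOH, rt) gives (E)-1-[2,4-bis(allyloxy)-6-hydroxyphenyl]-3-[4-(allyloxy)-3-methoxyphenyl]prop-2-en-1-one F10. NaOAc in refluxing EtOH closes it by oxa-Michael addition to racemic 5,7-bis(allyloxy)-2-[4-(allyloxy)-3-methoxyphenyl]chroman-4-one F11. Preparative chromatography on a polysaccharide chiral stationary phase should deliver 11, and the (2R)-5,7-bis(allyloxy)-2-[4-(allyloxy)-3-methoxyphenyl]chroman-4-one F12 is re-equilibrated with NaOAc through F10 and recycled.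

3. Step 7. Exchange at three sites may stop short, and ruthenium hydride species formed in the presence of free ortho phenols may move the allyl double bonds into conjugation before metathesis, shortening the side chains. Fallback: the phenols are masked first, setting out from 14 and returning at 16. Ac2O/pyridine with catalytic DMAP gives (2S)-2-(4-acetoxy-3-allyl-5-methoxyphenyl)-6,8-diallyl-4-oxochromane-5,7-diyl diacetate F13. Cross-metathesis under the conditions of step 7 gives (2S)-2-[4-acetoxy-3-methoxy-5-(3-methylbut-2-en-1-yl)phenyl]-6,8-bis(3-methylbut-2-en-1-yl)-4-oxochromane-5,7-diyl diacetate F14. Near-neutral deacetylation (NH4OAc, MeOH/H2O, rt) then frees 16 without exposing C2 to base.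

Further compounds
F1 | step 6 | 6,8-diallyl-5,7-dihydroxy-4H-chromen-4-one | O=c1ccoc2c(CC=C)c(O)c(CC=C)c(O)c12
F2 | step 6 | 6,8-diallyl-5,7-bis(methoxymethoxy)-4H-chromen-4-one | O=c1ccoc2c(CC=C)c(OCOC)c(CC=C)c(OCOC)c12
F3 | step 6 | 2-allyl-4-bromo-6-methoxyphenol | C=CCc1cc(Br)cc(OC)c1O
F4 | step 6 | 1-allyl-5-bromo-3-methoxy-2-(methoxymethoxy)benzene | C=CCc1cc(Br)cc(OC)c1OCOC
F5 | step 6 | [3-allyl-5-methoxy-4-(methoxymethoxy)phenyl]lithium | [Li]c1cc(CC=C)c(OCOC)c(OC)c1
F6 | step 6 | lithium [3-allyl-5-methoxy-4-(methoxymethoxy)phenyl]tri(propan-2-yloxy)borate | [Li+].CC(C)O[B-](OC(C)C)(OC(C)C)c1cc(CC=C)c(OCOC)c(OC)c1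
F7 | step 6 | [3-allyl-5-methoxy-4-(methoxymethoxy)phenyl]boronic acid | OB(O)c1cc(CC=C)c(OCOC)c(OC)c1
F8 | step 6 | (2S)-6,8-diallyl-2-[3-allyl-5-methoxy-4-(methoxymethoxy)phenyl]-5,7-bis(methoxymethoxy)chroman-4-one | COCOc1c(CC=C)cc([C@@H]2CC(=O)c3c(OCOC)c(CC=C)c(OCOC)c(CC=C)c3O2)cc1OC
F9 | step 5 | 4-(allyloxy)-3-methoxybenzaldehyde | C=CCOc1ccc(C=O)cc1OC
F10 | step 5 | (E)-1-[2,4-bis(allyloxy)-6-hydroxyphenyl]-3-[4-(allyloxy)-3-methoxyphenyl]prop-2-en-1-one | C=CCOc1ccc(/C=C/C(=O)c2c(O)cc(OCC=C)cc2OCC=C)cc1OC
F11 | step 5 | racemic 5,7-bis(allyloxy)-2-[4-(allyloxy)-3-methoxyphenyl]chroman-4-one | C=CCOc1ccc(C2CC(=O)c3c(OCC=C)cc(OCC=C)cc3O2)cc1OC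
F12 | step 5 | (2R)-5,7-bis(allyloxy)-2-[4-(allyloxy)-3-methoxyphenyl]chroman-4-one | C=CCOc1ccc([C@H]2CC(=O)c3c(OCC=C)cc(OCC=C)cc3O2)cc1OC
F13 | step 7 | (2S)-2-(4-acetoxy-3-allyl-5-methoxyphenyl)-6,8-diallyl-4-oxochromane-5,7-diyl diacetate | COc1cc([C@@H]2CC(=O)c3c(OC(C)=O)c(CC=C)c(OC(C)=O)c(CC=C)c3O2)cc(CC=C)c1OC(C)=O
F14 | step 7 | (2S)-2-[4-acetoxy-3-methoxy-5-(3-methylbut-2-en-1-yl)phenyl]-6,8-bis(3-methylbut-2-en-1-yl)-4-oxochromane-5,7-diyl diacetate | COc1cc([C@@H]2CC(=O)c3c(OC(C)=O)c(CC=C(C)C)c(OC(C)=O)c(CC=C(C)C)c3O2)cc(CC=C(C)C)c1OC(C)=O
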